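**Retrosynthetic overview**
1. Ring B is cut last. N5–C6 goes back to an N5–H piperidine and a C6 aldehyde (amino aldehyde → cyclic iminium → hydride).
2. The C12 carbinol goes back to a C12 ketone (spiro-ketol), which is reduced under direction of the C9–OH.
3. The key cascade makes two C–C bonds in one flask: C10–C10a by a decarboxylative Mannich reaction on a Δ1-piperideine (ring A, self-assembled from a δ-amino aldehyde), then C9–C13 by attack of the tetronate γ-carbon on the C9 ketone (ring C).
4. The acid partner comes from tert-butyl acetoacetate, cinnamyl bromide (C6–C9), methyl L-lactate triflate (C11, by inversion) and methyl tetronate (ring D, from ethyl 2-methylacetoacetate).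
5. The amine partner comes from 6-bromohex-1-ene, NaNO2 and propanal; a catalytic syn-Henry reaction sets C1' and C4. The rings form in the order D, A, C, B.

Assumption and numbering: the biosynthesis is taken as Δ1-piperideine → Mannich extension at C10a → attack of tetronate C13 on a C9 ketone → reduction at C12, with the azepane closed by amino-aldehyde/iminium reduction; atoms are N5, C1–C4, C6–C10, C10a, C11 (CHMe), C12 (CHOH), C13 (spiro), C1' (side-chain carbinol); rings are A piperidine, B azepane, C cyclopentane, D butenolide.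

**Step 1**
Reactants: 1 ethyl 2-methyl-3-oxobutanoate
Product: 3 4-hydroxy-3-methylfuran-2(5H)-one (3-methyltetronic acid), via bromo keto ester 2 (not isolated)
Conditions: Br2 (1.0 equiv), CHCl3, 0→23 °C, 16 h; evaporate; neat, 110 °C, 3 h
Reagents that add atoms: none
Why: Bromination (the first-formed 2-bromide migrates to C4 under HBr) followed by thermal lactonisation with loss of bromoethane is the classical tetronic acid synthesis; no stereocentre is formed.

**Step 2**
Reactants: 3 4-hydroxy-3-methylfuran-2(5H)-one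
Product: 4 4-methoxy-3-methylfuran-2(5H)-one (ring D)
Conditions: Me2SO4 (1.1 equiv), K2CO3 (1.2 equiv), acetone, reflux, 4 h
Reagents that add atoms: dimethyl sulfate COS(=O)(=O)OC
Why: Williamson-type O-alkylation of the vinylogous acid gives the methyl tetronate; no stereocentre is formed.

**Step 3**
Reactants: 5 methyl (S)-lactate
Product: 6 methyl (2S)-2-(trifluoromethylsulfonyloxy)propanoate
Conditions: (CF3SO2)2O (1.05 equiv), 2,6-lutidine (1.1 equiv), CH2Cl2, −78→0 °C; used the same day
Reagents that add atoms: trifluoromethanesulfonic anhydride O=S(=O)(OS(=O)(=O)C(F)(F)F)C(F)(F)F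
Why: O-Sulfonylation does not touch the C–O bond, so the (S) centre is retained.

**Step 4**
Reactants: 7 tert-butyl 3-oxobutanoate; 8 (E)-cinnamyl bromide; 6 methyl (2S)-2-(trifluoromethylsulfonyloxy)propanoate
Product: 10 1-tert-butyl 4-methyl (3S)-3-methyl-2-[(4E)-5-phenylpent-4-enoyl]butanedioate (C2 epimers), via keto ester enolate 9 (not isolated)
Conditions: NaH (1.1 equiv), THF, 0 °C; n-BuLi (1.05 equiv), 0 °C; 8 (1.0 equiv), 0 °C, 30 min; then 6 (1.1 equiv), −78→0 °C
Reagents that add atoms: none
Why: Weiler dianion γ-alkylation is followed by SN2 C-alkylation of the remaining β-keto ester enolate with the α-triflyloxy ester, which proceeds with clean inversion and sets C11 as (S), while C10 is a labile mixture that is corrected in step 10.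

**Step 5**
Reactants: 10 1-tert-butyl 4-methyl (3S)-3-methyl-2-[(4E)-5-phenylpent-4-enoyl]butanedioate; 4 4-methoxy-3-methylfuran-2(5H)-one
Product: 11 tert-butyl (3S)-4-(3-methoxy-4-methyl-5-oxo-2,5-dihydrofuran-2-yl)-3-methyl-4-oxo-2-[(4E)-5-phenylpent-4-enoyl]butanoate (C10 and C13 labile)
Conditions: 10 + LiN(i-Pr)2 (1.0 equiv), THF, −78 °C; cannulate into 4 (2.2 equiv) + LiN(i-Pr)2 (2.2 equiv), THF, −78→−20 °C; 1 M HCl quench
Reagents that add atoms: none
Why: This is a crossed Claisen γ-acylation of the lithium dienolate of 4 in which the β-keto ester is masked as its enolate (so only the methyl ester is electrophilic), the second equivalent of dienolate deprotonates the acidic 5-acyl tetronate and drives the reaction, and no base strong enough to remove the C11 proton is present, so C11 stays (S).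

**Step 6**
Reactants: 11 tert-butyl ester from step 5
Product: 12 (3S)-4-(3-methoxy-4-methyl-5-oxo-2,5-dihydrofuran-2-yl)-3-methyl-4-oxo-2-[(4E)-5-phenylpent-4-enoyl]butanoic acid
Conditions: CF3CO2H–CH2Cl2 (1:4), 0 °C, 1 h; evaporate cold; use at once
Reagents that add atoms: none
Why: E1 acidolysis of the tert-butyl ester frees the β-keto acid without base or heat, the disubstituted styrenyl alkene tolerates cold dilute acid, and no stereocentre is touched.

**Step 7**
Reactants: 13 6-bromohex-1-ene
Product: 14 6-nitrohex-1-ene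
Conditions: NaNO2 (1.5 equiv), urea, DMF, 23 °C, 6 h
Reagents that add atoms: sodium nitrite [Na+].[O-]N=O
Why: Kornblum SN2 displacement of a primary bromide by nitrite gives the nitroalkane; no stereocentre is formed.

**Step 8**
Reactants: 14 6-nitrohex-1-ene; 15 propanal
Product: 16 (3R,4R)-4-nitronon-8-en-3-ol
Conditions: 14 (2 equiv, excess recovered), LaLi3[(S)-6,6'-bis(triethylsilylethynyl)-1,1'-binaphthalene-2,2'-diolate]3 (5 mol %), THF, −40 °C, 72 h; chromatography removes the minor anti isomer
Reagents that add atoms: none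
Why: In this catalytic asymmetric Henry (nitroaldol) reaction the La/Li binaphthoxide binds aldehyde and nitronate together and is syn(threo)-selective for linear aldehydes, and the (S)-ligand is chosen because the (R)-ligand gives the (S,S)-threo series, so C1' and C4 are both set (R) by the catalyst.

**Step 9**
Reactants: 16 (3R,4R)-4-nitronon-8-en-3-ol
Product: 17 (3R,4R)-4-aminonon-8-en-3-ol
Conditions: Zn dust (10 equiv), 2 M HCl–EtOH, 0→23 °C; aq. NH3 work-up
Reagents that add atoms: none
Why: Dissolving-metal reduction of the nitro group is run in acid, where retro-Henry cleavage and C4 epimerisation are shut off and the terminal alkene is inert, so both centres are retained.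

**Step 10 (key step)**
Reactants: 17 (3R,4R)-4-aminonon-8-en-3-ol; 12 β-keto acid from step 6
Product: 21 spiro-ketol (1'R,4R,9S,10R,10aS,11S,13R) having rings A C D closed and N5–H and a C12 ketone and at C9 an OH plus an (E)-4-phenylbut-3-enyl chain, via amino aldehyde 18 (not isolated), via cyclic imine 19 (not isolated), via open Mannich base 20 (not isolated)
Conditions: 17, HCl (1.1 equiv), MeOH–CH2Cl2, O3, −78 °C; Me2S; N2 purge and evaporation (removes CH2O); then 12 (0.8 equiv), MeCN–NaH2PO4/Na2HPO4 buffer (pH 7.2), 23 °C, 24 h, then 40 °C, 12 h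
Reagents that add atoms: none
Why: Proposed new method: the unmasked δ-amino aldehyde closes to imine 19 as lysine-type piperideines do, its protonated form is attacked at C10a by the enol released from β-keto acid 12 (loss of CO2 makes C10, not C8 or C13, the irreversible nucleophile), β-amino ketone 20 equilibrates by retro-Mannich/retro-aza-Michael to the diequatorial 2,6-cis piperidine (10aS), and the enolised 5-acyl tetronate then adds to the C9 ketone in a five-ring aldol that fixes labile C10 trans to the lactate-derived C11 methyl (10R), places the C8 chain trans to the piperidine (9S) and puts the small lactone oxygen rather than the C(OMe)= arm on the crowded piperidine face (13R); the closest known reaction types are the Schöpf-type decarboxylative Mannich reaction of Δ1-piperideines with β-keto acids and the aldol spirocyclisation of 5-substituted methyl tetronates onto ketones.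

**Step 11**
Reactants: 21 spiro-ketol
Product: 22 spiro-diol (1'R,4R,9S,10R,10aS,11S,12S,13R)
Conditions: Me4NBH(OAc)3 (5 equiv), MeCN–AcOH (1:1), −20 °C, 12 h
Reagents that add atoms: none
Why: In this Evans–Saksena hydroxyl-directed reduction the boron bound to the C9–OH delivers hydride to the same face of the C12 ketone, which is also the face free of the C11 methyl and the C(OMe)= arm, giving the trans-1,3-diol (12S), and the acidic medium suppresses retro-aldol.

**Step 12**
Reactants: 22 spiro-diol
Product: 25 target CNP0267781.1, via amino aldehyde 23 (not isolated), via cyclic iminium ion 24 (not isolated)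
Conditions: 22, CF3CO2H (1.1 equiv), CH2Cl2–MeOH, O3 (Sudan Red 7B end point), −78 °C; Me2S; evaporate; i-Pr2NEt (1.1 equiv), NaBH(OAc)3 (2 equiv), ClCH2CH2Cl (5 mM), 0→23 °C
Reagents that add atoms: none
Why: Selective ozonolysis of the styrenyl alkene (the amine is protected as its salt and the push–pull tetronate alkene is much less reactive) unmasks the C6 aldehyde, which condenses with N5 to the seven-membered iminium ion and is reduced in an intramolecular reductive amination; no stereocentre is formed because the trans B/C junction is already built into 22.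

**Compound list**
1 | ethyl 2-methyl-3-oxobutanoate | CCOC(=O)C(C)C(C)=O | starting material
2 | ethyl 4-bromo-2-methyl-3-oxobutanoate | CCOC(=O)C(C)C(=O)CBr | intermediate
3 | 4-hydroxy-3-methylfuran-2(5H)-one | CC1=C(O)COC1=O | intermediate
4 | 4-methoxy-3-methylfuran-2(5H)-one | COC1=C(C)C(=O)OC1 | intermediate
5 | methyl (S)-lactate | C[C@H](O)C(=O)OC | starting material
6 | methyl (2S)-2-(trifluoromethylsulfonyloxy)propanoate | C[C@H](OS(=O)(=O)C(F)(F)F)C(=O)OC | intermediate
7 | tert-butyl 3-oxobutanoate | CC(=O)CC(=O)OC(C)(C)C | starting material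
8 | (E)-cinnamyl bromide | BrC/C=C/c1ccccc1 | starting material
9 | tert-butyl (6E)-3-oxo-7-phenylhept-6-enoate (present as its enolate) | O=C(CC/C=C/c1ccccc1)CC(=O)OC(C)(C)C | intermediate
10 | 1-tert-butyl 4-methyl (3S)-3-methyl-2-[(4E)-5-phenylpent-4-enoyl]butanedioate | O=C(CC/C=C/c1ccccc1)C(C(=O)OC(C)(C)C)[C@H](C)C(=O)OC | intermediate
11 | tert-butyl (3S)-4-(3-methoxy-4-methyl-5-oxo-2,5-dihydrofuran-2-yl)-3-methyl-4-oxo-2-[(4E)-5-phenylpent-4-enoyl]butanoate | O=C(CC/C=C/c1ccccc1)C(C(=O)OC(C)(C)C)[C@H](C)C(=O)C1OC(=O)C(C)=C1OC | intermediate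
12 | (3S)-4-(3-methoxy-4-methyl-5-oxo-2,5-dihydrofuran-2-yl)-3-methyl-4-oxo-2-[(4E)-5-phenylpent-4-enoyl]butanoic acid | O=C(CC/C=C/c1ccccc1)C(C(=O)O)[C@H](C)C(=O)C1OC(=O)C(C)=C1OC | intermediate
13 | 6-bromohex-1-ene | BrCCCCC=C | starting material
14 | 6-nitrohex-1-ene | [O-][N+](=O)CCCCC=C | intermediate
15 | propanal | CCC=O | starting material
16 | (3R,4R)-4-nitronon-8-en-3-ol | CC[C@@H](O)[C@H]([N+](=O)[O-])CCCC=C | intermediate
17 | (3R,4R)-4-aminonon-8-en-3-ol | CC[C@@H](O)[C@H](N)CCCC=C | intermediate
18 | (5R,6R)-5-amino-6-hydroxyoctanal (hydrochloride in the flask) | CC[C@@H](O)[C@H](N)CCCC=O | intermediate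
19 | (1R)-1-[(2R)-2,3,4,5-tetrahydropyridin-2-yl]propan-1-ol | CC[C@@H](O)[C@H]1CCCC=N1 | intermediate
20 | 5-{(2S,7E)-3-[(2S,6R)-6-[(1R)-1-hydroxypropyl]piperidin-2-yl]-2-methyl-4-oxo-8-phenyloct-7-enoyl}-4-methoxy-3-methylfuran-2(5H)-one (C10 and C13 labile) | CC[C@@H](O)[C@H]1CCC[C@H](N1)C(C(=O)CC/C=C/c1ccccc1)[C@H](C)C(=O)C1OC(=O)C(C)=C1OC | intermediate
21 | (5R,7S,8R,9S)-9-hydroxy-8-[(2S,6R)-6-[(1R)-1-hydroxypropyl]piperidin-2-yl]-4-methoxy-3,7-dimethyl-9-[(3E)-4-phenylbut-3-en-1-yl]-1-oxaspiro[4.4]non-3-ene-2,6-dione | CC[C@@H](O)[C@H]1CCC[C@H](N1)[C@H]2[C@H](C)C(=O)[C@@]3(OC(=O)C(C)=C3OC)[C@]2(O)CC/C=C/c1ccccc1 | intermediate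
22 | (5R,6S,7S,8R,9S)-6,9-dihydroxy-8-[(2S,6R)-6-[(1R)-1-hydroxypropyl]piperidin-2-yl]-4-methoxy-3,7-dimethyl-9-[(3E)-4-phenylbut-3-en-1-yl]-1-oxaspiro[4.4]non-3-en-2-one | CC[C@@H](O)[C@H]1CCC[C@H](N1)[C@H]2[C@H](C)[C@H](O)[C@@]3(OC(=O)C(C)=C3OC)[C@]2(O)CC/C=C/c1ccccc1 | intermediate
23 | 3-{(5R,6S,7S,8R,9S)-6,9-dihydroxy-8-[(2S,6R)-6-[(1R)-1-hydroxypropyl]piperidin-2-yl]-4-methoxy-3,7-dimethyl-2-oxo-1-oxaspiro[4.4]non-3-en-9-yl}propanal | CC[C@@H](O)[C@H]1CCC[C@H](N1)[C@H]2[C@H](C)[C@H](O)[C@@]3(OC(=O)C(C)=C3OC)[C@]2(O)CCC=O | intermediate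
24 | N5=C6 iminium ion of the target skeleton | CC[C@@H](O)[C@H]1CCC[C@H]2[C@H]3[C@H](C)[C@H](O)[C@@]4(OC(=O)C(C)=C4OC)[C@]3(O)CCC=[N+]12 | intermediate
25 | CNP0267781.1 (1'R,4R,9S,10R,10aS,11S,12S,13R) | CC[C@@H](O)[C@H]1CCC[C@H]2[C@H]3[C@H](C)[C@H](O)[C@@]4(OC(=O)C(C)=C4OC)[C@]3(O)CCCN12 | target

**Totals**
- Total step count: 12.
- Longest linear sequence: 7 steps (steps 1, 2, 5, 6, 10, 11, 12). The branch through steps 3, 4, 5, 6, 10, 11, 12 is equally long. The amine branch is 6 steps.

**The three steps most likely to fail**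

**Step 10.**
- The nucleophilic carbon is tertiary and hindered.
- The ketol must win against the stabilised open enol.
- The C10/C10a relationship rests on the C11 anchor outweighing the intrinsic anti preference of the Mannich base.

The fallback sets out from 16 (with 12) and comes back to the route at 20. It makes the C10–C10a link as a C=C bond first and closes ring A by aza-Michael addition. Ozonolysis of 16 (O3, then Me2S) gives (5R,6R)-6-hydroxy-5-nitrooctanal F3. A piperidinium acetate-catalysed decarboxylative Knoevenagel (Doebner-type) condensation with 12 gives 4-methoxy-3-methyl-5-{(2S,8R,9R)-9-hydroxy-2-methyl-8-nitro-3-[(4E)-5-phenylpent-4-enoyl]undec-3-enoyl}furan-2(5H)-one F4. Zn/AcOH then reduces the nitro group, and the amine adds 6-exo to the enone under thermodynamic 2,6-cis control to give 20. Compound 20 is closed to 21 in buffered AcOH.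

**Step 5.** An α-branched methyl ester next to an enolate is a sluggish acyl donor for a stabilised dienolate. The fallback sets out from 10 (with 4) and comes back at 11. It forms the C12–C13 bond at the aldehyde oxidation level. Compound 10 is pre-enolised with NaH and reduced with i-Bu2AlH at −78 °C to tert-butyl (3S)-3-methyl-4-oxo-2-[(4E)-5-phenylpent-4-enoyl]butanoate F1. Lithiated 4 adds to the aldehyde (vinylogous aldol) to give tert-butyl (3S)-4-hydroxy-4-(3-methoxy-4-methyl-5-oxo-2,5-dihydrofuran-2-yl)-3-methyl-2-[(4E)-5-phenylpent-4-enoyl]butanoate F2. Dess–Martin oxidation of its only hydroxyl gives 11.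

**Step 12.** A doubly α-branched secondary amine must form a seven-membered iminium ion across a trans-disubstituted cyclopentane. The fallback sets out from 22 and comes back at 25. It replaces iminium chemistry by SN2 ring closure. Ozonolysis with NaBH4 work-up gives (5R,6S,7S,8R,9S)-6,9-dihydroxy-9-(3-hydroxypropyl)-8-[(2S,6R)-6-[(1R)-1-hydroxypropyl]piperidin-2-yl]-4-methoxy-3,7-dimethyl-1-oxaspiro[4.4]non-3-en-2-one F5. Its single primary hydroxyl is activated selectively with PPh3/CBr4/Et3N and displaced by N5 (7-exo-tet) to give 25.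

**Further compounds**
F1 | step 5 | tert-butyl (3S)-3-methyl-4-oxo-2-[(4E)-5-phenylpent-4-enoyl]butanoate | O=C(CC/C=C/c1ccccc1)C(C(=O)OC(C)(C)C)[C@H](C)C=O
F2 | step 5 | tert-butyl (3S)-4-hydroxy-4-(3-methoxy-4-methyl-5-oxo-2,5-dihydrofuran-2-yl)-3-methyl-2-[(4E)-5-phenylpent-4-enoyl]butanoate | O=C(CC/C=C/c1ccccc1)C(C(=O)OC(C)(C)C)[C@H](C)C(O)C1OC(=O)C(C)=C1OC
F3 | step 10 | (5R,6R)-6-hydroxy-5-nitrooctanal | CC[C@@H](O)[C@H]([N+](=O)[O-])CCCC=O
F4 | step 10 | 4-methoxy-3-methyl-5-{(2S,8R,9R)-9-hydroxy-2-methyl-8-nitro-3-[(4E)-5-phenylpent-4-enoyl]undec-3-enoyl}furan-2(5H)-one | CC[C@@H](O)[C@H]([N+](=O)[O-])CCCC=C(C(=O)CC/C=C/c1ccccc1)[C@H](C)C(=O)C1OC(=O)C(C)=C1OC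
F5 | step 12 | (5R,6S,7S,8R,9S)-6,9-dihydroxy-9-(3-hydroxypropyl)-8-[(2S,6R)-6-[(1R)-1-hydroxypropyl]piperidin-2-yl]-4-methoxy-3,7-dimethyl-1-oxaspiro[4.4]non-3-en-2-one | CC[C@@H](O)[C@H]1CCC[C@H](N1)[C@H]2[C@H](C)[C@H](O)[C@@]3(OC(=O)C(C)=C3OC)[C@]2(O)CCCO
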